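**Analysis of the target**

Numbering used throughout: ring A is C1 (spiro), C2 (=O), C3 (two prenyl groups), C4 (enol OH) = C5 (isobutyryl), C6 (=O); ring B is C1, C7H2, C8H, C9H, C10(CH3)(OH), C11H2; ring C is C8, C12(CH3)(OH), C14H2, C13H2, C9.

The target (20) is a spiro compound. A dearomatised acylphloroglucinol (ring A, an enolised cyclohexane-1,3,5-trione) shares the quaternary carbon C1 with the six-membered ring B of a trans-hydrindane (rings B and C). It has five stereocentres, (1R,8S,9R,10S,12R) in this numbering. C8–H and C9–H are trans-diaxial on ring B. The C10 hydroxyl is axial and lies on the same face as C8–H and as the C1–C2 bond. The C12 hydroxyl is cis to the C8–C7 bond.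

C1 is stereogenic only because the C2 branch (next to the diprenyl carbon) differs from the C6 branch (next to the acyl-bearing carbon). Its two carbonyl substituents therefore have to be told apart by a remote element of ring B. The sensitive groups are two tertiary alcohols (ionisation and dehydration under acid), an acidic, ambident and retro-Claisen-prone β-triketone, and two prenyl alkenes that tolerate neither electrophilic halogen nor allylic oxidants. The C10 hydroxyl sits 1,3-diaxial to the C2 carbonyl.

The hard points are the remote differentiation at C1, a trans ring fusion that must never become epimerisable once set, and an axial C10–O bond on the more hindered face of ring B. The structural feature on which the route rests is that C8 and C9 are the α- and β-carbons of cyclopent-2-en-1-one, with C12 as its carbonyl carbon. The trans ring fusion is therefore the result of a vicinal difunctionalisation of that enone.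

**Retrosynthetic reasoning**

*20 to 17 and 18.* Both C3–CH2 bonds are cut last. The prenyl alkenes would not survive the allylic oxidation and the iodine-mediated lactonisation used earlier, and C3 is the only enolisable CH2 of ring A, so it is the natural site of a double C-alkylation of 17 with 18. The forward reaction must favour carbon over oxygen alkylation and must go twice.

*17 to 16, then 16 to 13 and 14.* Ring A is opened at C5–C6 (Claisen condensation) and then at C2–C3. The diketone 14 holds C3, C4, C5 and the isobutyryl group in the right order. Its two nucleophilic carbons have graded reactivity: the terminal carbon of its dianion 15 is the strong one, the central carbon the weak one. The two electrophilic carbons on C1 must be graded to match. In 13 one is a strained lactone carbonyl (the future C2, cis to the C10 oxygen) and the other a methyl ester (the future C6). The forward sequence has to deliver the terminal carbon of 15 to the lactone and only then close C5 onto the ester. The chemoselectivity of the first event thus becomes the configuration of C1.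

*13 to 12 to 11.* The C10–O bond is cut. In 11, C1 carries two identical ester groups and is not yet a stereocentre, and C10 is an exocyclic methylene carbon. Hydration of that alkene by an external reagent would approach anti to the axial ester and would probably place the oxygen equatorial, which is the wrong epimer. The axial ester is therefore used as the oxygen donor. Lactonisation onto C10 is possible only across the 1,3-diaxial positions of the locked chair of ring B, on the face of C8–H, so a single ring closure sets C10 and C1 together. A halolactonisation followed by reductive removal of the halogen avoids the acid that the C12 carbinol would not tolerate.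

*11 to 10 to 9 to 8.* Ring B is opened at C1–C11, an intramolecular allylic alkylation of the malonate carbon. The allyl unit attached through its central carbon C10 has two equivalent termini, so the closure has no regiochemical ambiguity and leaves the C10 methylene group needed above. This requires allylic oxygenation of the isopropenyl methyl group of 8 and activation as the carbonate 10.

*8 to 7.* The C12–CH3 bond is cut. Adding the methyl group while the five-membered ring is still monocyclic lets the freely rotating C8 side chain shield one face of the ketone. It also removes the carbonyl group before ring B exists, so C8 stops being epimerisable.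

*7 to 5, 4 and 2.* The C9–C10 and C8–C7 bonds are cut together. A catalytic asymmetric conjugate addition of 4 to 5 sets C9 and gives the regiodefined enolate 6. Michael trapping of 6 by 2 sets C8 trans and brings in C7, C1, C2 and C6 in one reagent. All risk concerning absolute configuration is concentrated in this one step, on compounds that cost little to make.

*4 to 3, 2 to 1.* The Grignard reagent 4 comes from 3 by magnesium insertion, and the acceptor 2 from 1 by condensation with a one-carbon aldehyde unit.

**Alternatives that were turned down**

Alternative 1: Ring A would be assembled by a cyclobutenone–alkyne benzannulation that stops at the dienone stage.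
- Disconnection: C5–C6 and C3–C4 are cut, and C1–C6 is broken and re-formed, leading back to the spiro 3-ethoxycyclobutenone A1 and the silyloxyalkyne A2.
- Forward key step: heating opens A1 to a vinylketene, A2 adds in a [2+2] sense, the new four-membered ring opens again, and a 6π electrocyclisation gives the spiro cyclohexadienone A3.
- For: all six carbons of ring A and the oxygen pattern at C2, C4 and C6 arrive in one reagent-free thermal step with fixed regiochemistry. In the economy of building ring A this is stronger than the chosen route, which needs three steps.
- Against: C1 belongs to the four-membered ring that opens. In the vinylketene it is a planar alkylidene carbon, so any configuration at the spiro centre is erased and is decided only in the electrocyclisation by the facial bias of ring B, with no element that enforces it. A3 still lacks the two prenyl groups and the C5 acyl group, and its enol ethers and silyl ethers must be removed. A1 itself presupposes a fully built hydrindane with a one-carbon acyl function on C1.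
- Comparison: the chosen route offers instead a C1 configuration that follows by geometric necessity from C10 through the lactone, and hydroxyl groups that are never protected.

Alternative 2: Both carbocycles would be made from an open chain in one Lewis-acid-promoted cascade.
- Disconnection: C8–C9 and C1–C11 are cut, giving the acyclic hydroxy enal A4, whose C12 carbinol could come from a terpene by asymmetric epoxidation.
- Forward key step: a dialkylaluminium chloride Lewis acid induces a conjugate ene reaction (ring C), and the aldehyde so formed undergoes a carbonyl-ene reaction with the new isopropenyl group (ring B), giving the trans-hydrindane diol A5.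
- For: it reaches the bicyclic core in one step from a chain. This is clearly shorter than the five steps from 5 to 11 in the chosen route, and C12 comes from a dependable source.
- Against: the γ-hydroxy enal is exposed to ionisation and fragmentation under the Lewis acid. The relative configuration of C8 and C9 to C12 depends on one transition-state preference. Most seriously, A5 ends with C1 as a secondary carbinol. C1 must then be oxidised and made quaternary by two further C–C bonds to two carbonyl carbons that nothing distinguishes, and C10 would need external hydration on its hindered face.
- Comparison: the chosen route brings C1 in with both carbonyl carbons attached and lets C10 sort them.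

Alternative 3: A double methyl addition to a diketone would be coupled with lactonisation.
- Disconnection: both C–CH3 bonds (C10 and C12) and the lactone C–O bond are cut, leading to the trans-fused diketone gem-diester A6.
- Forward key step: an organocerium methyl donor adds to both ketones and the axial C10 alkoxide closes onto the axial ester, giving the bridged lactone ester A7, which is the same compound as 13.
- For: three stereocentres (C10, C12, C1) would be set in one operation, replacing steps 4 to 9 of the chosen route. Equatorial attack at C10, anti to the axial ester, gives the required axial alkoxide. In step economy this alternative is stronger.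
- Against: in A6 both ring-fusion carbons are α to a ketone (C8 to C12, C9 to C10), and a hydrindan-1-one prefers cis fusion, so the trans junction is thermodynamically fragile before and during the addition. Facial selectivity at C12 in the rigid bicycle lacks the freely rotating α-substituent that controls it in 7. A6 also needs its own enantioselective synthesis.
- Comparison: the chosen route never places C9 next to a carbonyl group, removes the C12 carbonyl before ring B is closed, and sets each stereocentre in a separate event whose control element can be named. It pays for this with more steps.

Key step: step 3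

Assumption: the ligand enantiomer named in step 3 is taken to be the one that gives 9R. The sense of induction for an alkenyl group on cyclopentenone should be confirmed on the first run, and the mirror-image ligand used if it is reversed.

**Route**

Step 1
Reactants: 1 dimethyl malonate
Product: 2 dimethyl methylenemalonate (dimethyl 2-methylidenepropanedioate)
Conditions: (CH2O)n, Cu(OAc)2 (cat.), KOAc (cat.), AcOH, 100 °C; distil under reduced pressure, use at once
Reagents that add atoms: paraformaldehyde (as formaldehyde), C=O
Why: Knoevenagel condensation with loss of water; distillation cracks oligomers, and the monomer is used fresh because it polymerises readily.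

Step 2
Reactants: 3 2-bromopropene
Product: 4 isopropenylmagnesium bromide
Conditions: Mg turnings (I2-activated), Et2O, reflux; titrate
Reagents that add atoms: magnesium, [Mg]
Why: Standard Grignard formation by magnesium insertion; Et2O is chosen because strongly coordinating THF lowers the selectivity of the copper-catalysed step.

Step 3
Reactants: 5 cyclopent-2-en-1-one; 4 isopropenylmagnesium bromide; 2 dimethyl methylenemalonate
Product: 7 dimethyl 2-{[(1S,5R)-2-oxo-5-(prop-1-en-2-yl)cyclopentyl]methyl}propanedioate, via bromomagnesium enolate 6 (not isolated)
Conditions: CuBr·SMe2 (5 mol %), (RP)-1-[(R)-α-(dimethylamino)-2-(diphenylphosphino)benzyl]-2-(diphenylphosphino)ferrocene (6 mol %), t-BuOMe, −78 °C, slow addition of 4 (1.15 equiv); then 2 (1.2 equiv), −78 → −40 °C; aq. NH4Cl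
Reagents that add atoms: none
Why: Transmetalation of 4 to the ligated monovalent copper bromide gives a chiral alkenylcopper–magnesium species that binds the enone as a π-complex, passes through a trivalent copper β-adduct and reductively eliminates to the bromomagnesium enolate 6 with the new C9–C10 bond. The closest known reaction type is the copper-catalysed asymmetric conjugate addition of Grignard reagents to cyclic enones with ferrocenyl diphosphines, followed by in situ trapping of the enolate with a Michael acceptor. Enolate 6 then adds through C8 to the unsubstituted methylene carbon of 2 (C8–C7) and the resulting malonate enolate is protonated on work-up. No ring is closed in this step. C9 (R) is controlled by the catalyst, which delivers the isopropenyl group to one enantiotopic face of the flat enone. C8 (S) is controlled by the substrate, since the acceptor approaches the enolate anti to the new C9 substituent, and because C8 stays epimerisable next to the ketone the trans isomer is also the thermodynamic one. The step needs 1,4- over 1,2-addition and catalysed over background addition, which slow addition of 4 at −78 °C in a weakly coordinating ether should secure, and it needs a single Michael addition, which follows from the much higher nucleophilicity of the ketone enolate 6 over the stabilised malonate enolate and from slow addition of a slight excess of 2.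

Step 4
Reactants: 7 dimethyl 2-{[(1S,5R)-2-oxo-5-(prop-1-en-2-yl)cyclopentyl]methyl}propanedioate
Product: 8 dimethyl 2-{[(1S,2R,5R)-2-hydroxy-2-methyl-5-(prop-1-en-2-yl)cyclopentyl]methyl}propanedioate
Conditions: MeCeCl2 (3 equiv, from MeLi and anhydrous CeCl3), THF, −78 °C; aq. NH4Cl
Reagents that add atoms: methylcerium dichloride, C[Ce](Cl)Cl (made from methyllithium, [Li]C)
Why: Organocerium 1,2-addition: the first equivalent converts the malonate into its unreactive enolate (which also blocks lactonisation by the new alkoxide), and the weakly basic reagent then adds to the C12 ketone without enolising C8 or touching the esters. The methyl group enters anti to the adjacent C8 side chain, as nucleophiles do with trans-2,3-disubstituted cyclopentanones, so the C12 hydroxyl ends cis to C7 (12R).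

Step 5
Reactants: 8 dimethyl 2-{[(1S,2R,5R)-2-hydroxy-2-methyl-5-(prop-1-en-2-yl)cyclopentyl]methyl}propanedioate
Product: 9 dimethyl 2-{[(1S,2R,5R)-2-hydroxy-5-(3-hydroxyprop-1-en-2-yl)-2-methylcyclopentyl]methyl}propanedioate
Conditions: SeO2 (0.3 equiv), t-BuOOH (3 equiv), CH2Cl2, 0 °C → rt
Reagents that add atoms: selenium dioxide, O=[Se]=O (oxygen carrier); tert-butyl hydroperoxide, CC(C)(C)OO (terminal oxidant)
Why: Catalytic SeO2 allylic oxidation: an ene reaction at the terminal CH2 followed by a [2,3]-sigmatropic shift restores the 1,1-disubstituted alkene and hydroxylates the former methyl group. Allylic strain holds C9–H near the plane of the alkene, where it is poorly aligned for abstraction, and the neutral conditions leave the tertiary alcohol and the malonate untouched.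

Step 6
Reactants: 9 dimethyl 2-{[(1S,2R,5R)-2-hydroxy-5-(3-hydroxyprop-1-en-2-yl)-2-methylcyclopentyl]methyl}propanedioate
Product: 10 dimethyl 2-{[(1S,2R,5R)-2-hydroxy-5-{3-[(methoxycarbonyl)oxy]prop-1-en-2-yl}-2-methylcyclopentyl]methyl}propanedioate
Conditions: ClCO2Me, pyridine, CH2Cl2, 0 °C
Reagents that add atoms: methyl chloroformate, COC(=O)Cl
Why: Selective acylation of the primary allylic alcohol, the tertiary C12 hydroxyl being too hindered; the carbonate is chosen because on ionisation it supplies its own base.

Step 7
Reactants: 10 dimethyl 2-{[(1S,2R,5R)-2-hydroxy-5-{3-[(methoxycarbonyl)oxy]prop-1-en-2-yl}-2-methylcyclopentyl]methyl}propanedioate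
Product: 11 dimethyl (3R,3aS,7aR)-3-hydroxy-3-methyl-7-methylideneoctahydro-1H-indene-5,5-dicarboxylate (trans-fused; C10 exocyclic methylene, two CO2CH3 on C1)
Conditions: Pd(PPh3)4 (5 mol %), THF, 65 °C
Reagents that add atoms: none
Why: Intramolecular Tsuji–Trost allylic alkylation: zerovalent palladium ionises the carbonate, loss of CO2 leaves methoxide that deprotonates the malonate, and C1 attacks a terminus of the 2-substituted allyl unit to close the six-membered ring B (C1–C11). The two termini are equivalent, so either gives the same methylenecyclohexane; the trans arrangement at C8 and C9 becomes the trans ring fusion and no new stereocentre forms.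

Step 8
Reactants: 11 dimethyl (3R,3aS,7aR)-3-hydroxy-3-methyl-7-methylideneoctahydro-1H-indene-5,5-dicarboxylate
Product: 12 bridged iodolactone ester (1S,8S,9R,10S,12R): γ-lactone from the axial C1 carboxyl to the C10 oxygen, CH2I on C10, equatorial CO2CH3 on C1, free C12 hydroxyl
Conditions: I2 (3 equiv), MeCN, 0 °C → rt, dark; aq. Na2S2O3
Reagents that add atoms: iodine, II
Why: Iodolactonisation of a γ,δ-unsaturated methyl ester: the iodonium ion of the C10 methylene is opened at the tertiary carbon by the carbonyl oxygen of the axial ester (5-exo), and iodide removes the O-methyl group as iodomethane, so no acid is formed. In the locked chair of ring B only the axial ester, on the face of C8–H, can reach C10, so the axial C10–O bond (10S) and the configuration of C1 are set together; the C12 hydroxyl is trans-disposed and cannot compete.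

Step 9
Reactants: 12 bridged iodolactone ester
Product: 13 bridged lactone ester (1S,8S,9R,10S,12R): as 12 with CH3 in place of CH2I on C10
Conditions: Bu3SnH, AIBN (cat.), PhMe, 80 °C
Reagents that add atoms: none
Why: Radical chain dehalogenation; the primary radical takes hydrogen from the tin hydride faster than any acyloxy shift or fragmentation, and no stereocentre is touched.

Step 10
Reactants: 13 bridged lactone ester; 14 5-methylhexane-2,4-dione
Product: 16 hydroxy triketone ester (1R,8S,9R,10S,12R): C1 bears CO2CH3 (C6) and the chain C2(=O)–C3H2–C4(=O)–C5H2–C(=O)CH(CH3)2; free C10 and C12 hydroxyls (open form of a C2/C10 hemiketal), via dilithium dianion 15 (not isolated)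
Conditions: 14 (3.5 equiv), LiN(i-Pr)2 (7 equiv), THF, −78 → 0 °C; then 13, −78 → −20 °C; aq. NH4Cl
Reagents that add atoms: none
Why: Acylation of a β-diketone dianion at its terminal carbon: the more basic terminal carbon of 15 (the future C3) adds to the lactone carbonyl C2, the tetrahedral intermediate opens to release the C10 alkoxide, and the new triketone is at once deprotonated by excess 15, which protects it from over-addition. The strained bridged γ-lactone, fixed in the more electrophilic s-trans ester geometry, should react before the geminal methyl ester, so the carbonyl cis to the C10 oxygen becomes C2 and the lactone is translated into the configuration of C1.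

Step 11
Reactants: 16 hydroxy triketone ester
Product: 17 spiro trione (1R,8S,9R,10S,12R): ring A closed, C3 still CH2, isobutyryl on C5, C4 enol
Conditions: t-BuOK (5 equiv), THF, 0 → 50 °C; cold 1 M HCl to pH 3
Reagents that add atoms: none
Why: Intramolecular Claisen (Dieckmann-type) condensation: in the triketone dianion only C5 can reach the ester carbon C6 through a six-membered transition state, and the product is drained as its very stable triketone enolate. A non-nucleophilic alkoxide avoids retro-Claisen cleavage, and any O-acylated isomer equilibrates to the C-acylated product.

Step 12
Reactants: 17 spiro trione; 18 prenyl bromide (1-bromo-3-methylbut-2-ene)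
Product: 20 target, via 3-monoprenyl trione 19 (not isolated)
Conditions: NaOMe (3.5 equiv), MeOH, 0 °C; 18 (2.5 equiv), 0 °C → rt; aq. NH4Cl
Reagents that add atoms: none
Why: C-alkylation of a dearomatised acylphloroglucinol enolate, the reaction type that gives gem-diprenyl hop acids: C3 is the only enolisable CH2, the protic medium solvates the oxygen atoms and favours attack through carbon, and methoxide does not ionise the tertiary alcohols. The first prenylation leaves C3–H acidic, so the second follows in the same flask; no stereocentre is created or endangered.

**Compound list**

1 | dimethyl malonate | COC(=O)CC(=O)OC | starting material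
2 | dimethyl methylenemalonate | C=C(C(=O)OC)C(=O)OC | intermediate
3 | 2-bromopropene | CC(Br)=C | starting material
4 | isopropenylmagnesium bromide | CC(=C)[Mg]Br | intermediate
5 | cyclopent-2-en-1-one | O=C1C=CCC1 | starting material
6 | bromomagnesium (R)-3-(prop-1-en-2-yl)cyclopent-1-en-1-olate | Br[Mg]OC1=C[C@@H](CC1)C(C)=C | intermediate
7 | dimethyl 2-{[(1S,5R)-2-oxo-5-(prop-1-en-2-yl)cyclopentyl]methyl}propanedioate | COC(=O)C(C[C@H]1[C@@H](CCC1=O)C(C)=C)C(=O)OC | intermediate
8 | dimethyl 2-{[(1S,2R,5R)-2-hydroxy-2-methyl-5-(prop-1-en-2-yl)cyclopentyl]methyl}propanedioate | COC(=O)C(C[C@H]1[C@@H](CC[C@@]1(C)O)C(C)=C)C(=O)OC | intermediate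
9 | dimethyl 2-{[(1S,2R,5R)-2-hydroxy-5-(3-hydroxyprop-1-en-2-yl)-2-methylcyclopentyl]methyl}propanedioate | COC(=O)C(C[C@H]1[C@@H](CC[C@@]1(C)O)C(=C)CO)C(=O)OC | intermediate
10 | allylic methyl carbonate of 9 | COC(=O)C(C[C@H]1[C@@H](CC[C@@]1(C)O)C(=C)COC(=O)OC)C(=O)OC | intermediate
11 | dimethyl (3R,3aS,7aR)-3-hydroxy-3-methyl-7-methylideneoctahydro-1H-indene-5,5-dicarboxylate | COC(=O)C2(C[C@H]3[C@@H](CC[C@@]3(C)O)C(=C)C2)C(=O)OC | intermediate
12 | bridged iodolactone ester (1S,8S,9R,10S,12R) | O=C4[C@]2(C[C@H]3[C@@H](CC[C@@]3(C)O)[C@@](CI)(O4)C2)C(=O)OC | intermediate
13 | bridged lactone ester (1S,8S,9R,10S,12R) | O=C4[C@]2(C[C@H]3[C@@H](CC[C@@]3(C)O)[C@@](C)(O4)C2)C(=O)OC | intermediate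
14 | 5-methylhexane-2,4-dione | CC(C)C(=O)CC(C)=O | starting material
15 | dilithium 5-methylhexa-1,3-diene-2,4-diolate (dianion of 14) | C=C(O[Li])C=C(O[Li])C(C)C | intermediate
16 | hydroxy triketone ester (1R,8S,9R,10S,12R) | COC(=O)[C@@]2(C[C@H]3[C@@H](CC[C@@]3(C)O)[C@@](C)(O)C2)C(=O)CC(=O)CC(=O)C(C)C | intermediate
17 | spiro trione without prenyl groups (1R,8S,9R,10S,12R) | C1C(=O)[C@]2(C[C@H]3[C@@H](CC[C@@]3(C)O)[C@@](C)(O)C2)C(=O)C(C(=O)C(C)C)=C1O | intermediate
18 | prenyl bromide (1-bromo-3-methylbut-2-ene) | CC(C)=CCBr | starting material
19 | 3-monoprenyl trione (C3 epimers) | CC(C)=CCC1C(=O)[C@]2(C[C@H]3[C@@H](CC[C@@]3(C)O)[C@@](C)(O)C2)C(=O)C(C(=O)C(C)C)=C1O | intermediate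
20 | target | CC(C)=CCC1(CC=C(C)C)C(=O)[C@]2(C[C@H]3[C@@H](CC[C@@]3(C)O)[C@@](C)(O)C2)C(=O)C(C(=O)C(C)C)=C1O | target

**Step count and least certain steps**

Total: 12 steps. Longest linear sequence: 11 steps (step 1 or step 2, then steps 3 to 12).

Step 3 (key step).
- What may go wrong: erosion of enantioselectivity, because the small, flat cyclopentenone is poorly differentiated by the catalyst and the uncatalysed addition of the reactive alkenyl Grignard reagent competes. In the second stage, anionic oligomerisation of 2 may be started by the magnesium enolates.
- Fallback: an auxiliary-controlled route that sets out from 4 and 2 and returns at 7. The enantiopure enone (S)-2-(p-tolylsulfinyl)cyclopent-2-en-1-one F1 takes the place of 5. Pre-complexed with ZnBr2 in THF at −78 °C, it should accept 4 on the face away from the tolyl group. The chelated, stabilised β-keto sulfoxide enolate is then alkylated by 2 to give the sulfinyl ketone F2. Aluminium amalgam in aqueous THF cleaves the C–S bond, and protonation of the resulting enol gives the more stable trans ketone 7.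

Step 5.
- What may go wrong: abstraction of the ring methine hydrogen at C9 in the ene step, to which 1,1-disubstituted alkenes are prone. This would move the oxygen to C9 and erase that stereocentre. Over-oxidation of the primary allylic alcohol to the enal is also possible.
- Fallback: it sets out from 8 and returns at 11. Ene-type chlorination with Ca(OCl)2 and solid CO2 in CH2Cl2–H2O at 0 °C, in which the proton is lost from the methyl group, gives the allyl chloride F3. F3 is cyclised directly with NaH and catalytic Pd(PPh3)4 in THF; direct and allylic displacement give the same ring, so 11 results without the carbonate.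

Step 10.
- What may go wrong: attack of the dianion on the methyl ester instead of the lactone, which would reverse the orientation of ring A and hence the configuration of C1. Incomplete conversion through proton transfer is a second concern.
- Fallback: it sets out from 13 and returns at 17. LiOH in aqueous THF–MeOH followed by acidification gives the lactone acid F4; the lactone recloses, and the bridgehead position suppresses decarboxylation. With excess 15 the carboxylate is inert, so only the lactone can be opened, giving the triketo acid F5. Activation with 1,1'-carbonyldiimidazole, then DBU with catalytic DMAP, closes ring A by C-acylation, O-acyl isomers rearranging to the triketone 17.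

Step 12.
- What may go wrong: O-alkylation of the ambident enolate, stalling after the first prenylation because the second builds a quaternary carbon next to the spiro centre, and solvolysis of 18.
- Fallback: it sets out from 17 and returns at 20. Double allylation with allyl acetate and catalytic Pd(PPh3)4, in which O-allylation is reversible and funnels to carbon, gives the 3,3-diallyl trione F6. Cross-metathesis with 2-methylbut-2-ene and the second-generation Grubbs catalyst then converts both allyl groups into prenyl groups.

**Further compounds**

F1 | step 3 | (S)-2-(p-tolylsulfinyl)cyclopent-2-en-1-one | Cc1ccc(cc1)[S@](=O)C1=CCCC1=O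
F2 | step 3 | dimethyl 2-{[(2S)-5-oxo-2-(prop-1-en-2-yl)-1-[(S)-p-tolylsulfinyl]cyclopentyl]methyl}propanedioate (configuration at the sulfur-bearing carbon immaterial) | COC(=O)C(CC1([S@@](=O)c2ccc(C)cc2)[C@@H](CCC1=O)C(C)=C)C(=O)OC
F3 | step 5 | dimethyl 2-{[(1S,2R,5R)-5-(3-chloroprop-1-en-2-yl)-2-hydroxy-2-methylcyclopentyl]methyl}propanedioate | COC(=O)C(C[C@H]1[C@@H](CC[C@@]1(C)O)C(=C)CCl)C(=O)OC
F4 | step 10 | bridged lactone acid (carboxylic acid of 13) | O=C4[C@]2(C[C@H]3[C@@H](CC[C@@]3(C)O)[C@@](C)(O4)C2)C(=O)O
F5 | step 10 | hydroxy triketo acid (carboxylic acid of 16) | OC(=O)[C@@]2(C[C@H]3[C@@H](CC[C@@]3(C)O)[C@@](C)(O)C2)C(=O)CC(=O)CC(=O)C(C)C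
F6 | step 12 | 3,3-diallyl spiro trione | C=CCC1(CC=C)C(=O)[C@]2(C[C@H]3[C@@H](CC[C@@]3(C)O)[C@@](C)(O)C2)C(=O)C(C(=O)C(C)C)=C1O
A1 | alternative 1 | spiro 3-ethoxycyclobutenone (either configuration at the spiro carbon) | CCOC1=CC(=O)C12C[C@H]3[C@@H](CC[C@@]3(C)O[Si](CC)(CC)CC)[C@@](C)(O[Si](CC)(CC)CC)C2
A2 | alternative 1 | (triisopropylsilyloxy)acetylene | C#CO[Si](C(C)C)(C(C)C)C(C)C
A3 | alternative 1 | spiro 2-ethoxy-4-(triisopropylsilyloxy)cyclohexa-2,4-dienone | CCOC1=CC(O[Si](C(C)C)(C(C)C)C(C)C)=CC(=O)[C@@]12C[C@H]3[C@@H](CC[C@@]3(C)O[Si](CC)(CC)CC)[C@@](C)(O[Si](CC)(CC)CC)C2
A4 | alternative 2 | (R,E)-4-hydroxy-4,8-dimethylnona-2,7-dienal | O=C/C=C/[C@](C)(O)CCC=C(C)C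
A5 | alternative 2 | trans-hydrindane diol with C10 methylene and secondary C1 hydroxyl | O[C@@H]2C[C@H]3[C@@H](CC[C@@]3(C)O)C(=C)C2
A6 | alternative 3 | trans-fused diketone gem-diester | COC(=O)C1(C[C@H]2[C@@H](CCC2=O)C(=O)C1)C(=O)OC
A7 | alternative 3 | bridged lactone ester (identical with 13) | O=C4[C@]2(C[C@H]3[C@@H](CC[C@@]3(C)O)[C@@](C)(O4)C2)C(=O)OC
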